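The pyran ring is closed across its two opposite bonds in a convergent [3+3] union of the arene and terpenoid halves. The design exploits the para pair 5-OH/8-OMe of the benzene ring: in its p-quinone monoketal form C8a is a Michael-acceptor carbon and the formyl carbon is C4. In one flask, a Z-selective Wittig reaction of a β-silyloxy ylide, which already carries the C2 stereocentre and the trimethylcyclohexenyl chain, creates C3=C4; fluoride then frees the tertiary alkoxide O1, which adds to C8a, and loss of methanol rearomatises the ring to give the target with its free 5-OH. The precursor is a dearomatised tetramethoxy dienone aldehyde.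

Key step: step 10

Remark on locants: O1, C2, C3, C4, C4a, C5–C8 and C8a are the chromene locants of the target.

Assumption: compounds 1, 3 and 10 are taken as commercial, and in steps 2 and 5 the catalyst antipode is the one that delivers the drawn configuration (the other antipode would be used if the sense of induction proved reversed).

Step 1
Reactants: 1 hex-5-enal
Product: 2 2-methylidenehex-5-enal
Conditions: 37% aq. CH2O, pyrrolidine (10 mol %), propionic acid (10 mol %), i-PrOH, 45 °C
Reagents that add atoms: formaldehyde, C=O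
Why: Amine-catalysed α-methylenation of an aldehyde (Mannich condensation of the enamine with formaldehyde, then elimination of the amine) should install the 2-methylidene group without touching the remote alkene; no stereocentre is formed.

Step 2
Reactants: 2 2-methylidenehex-5-enal; 3 (3E)-3-methylpenta-1,3-diene
Product: 4 (1S,2R)-1-(but-3-en-1-yl)-2,3-dimethylcyclohex-3-ene-1-carbaldehyde
Conditions: (S)-oxazaborolidine from α,α-diphenylprolinol and o-tolylboronic acid, activated with HNTf2 (20 mol %), CH2Cl2, −78 → −40 °C
Reagents that add atoms: none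
Why: A Lewis-acid-catalysed enantioselective Diels–Alder reaction of a 2-substituted acrolein with the E-diene should join the methyl-bearing diene terminus to the quaternary carbon ("ortho" orientation directed by the terminal methyl group), place the formyl group cis to the C2 methyl group through the endo transition state, and take its absolute sense (1S,2R) from the enal face left open by the chiral oxazaborolidinium ion.

Step 3
Reactants: 4 (1S,2R)-1-(but-3-en-1-yl)-2,3-dimethylcyclohex-3-ene-1-carbaldehyde
Product: 5 4-[(1R,2S)-1,2,3-trimethylcyclohex-3-en-1-yl]but-1-ene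
Conditions: N2H4·H2O, KOH, diethylene glycol, 130 → 200 °C, under argon
Reagents that add atoms: none
Why: The Wolff–Kishner reduction should turn the formyl group on the quaternary carbon into the quaternary methyl group via the hydrazone anion and loss of N2; the carbon that bears it has no hydrogen, so no stereocentre can epimerise, and the isolated alkenes are inert when air is excluded (no diimide).

Step 4
Reactants: 5 4-[(1R,2S)-1,2,3-trimethylcyclohex-3-en-1-yl]but-1-ene
Product: 6 4-[(1S,2S)-1,2,3-trimethylcyclohex-3-en-1-yl]butan-2-one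
Conditions: PdCl2 (10 mol %), CuCl, O2 (1 atm), DMF–H2O, 23 °C
Reagents that add atoms: water, O
Why: The Wacker oxidation (Markovnikov hydroxypalladation, β-hydride elimination) should act only on the monosubstituted terminal alkene and leave the trisubstituted ring alkene and both stereocentres untouched.

Step 5
Reactants: 6 4-[(1S,2S)-1,2,3-trimethylcyclohex-3-en-1-yl]butan-2-one
Product: 7 (2R)-2-methyl-2-{2-[(1S,2S)-1,2,3-trimethylcyclohex-3-en-1-yl]ethyl}oxirane
Conditions: Me3S(O)I, NaH, THF, 23 °C; then 6, LaLi3[(R)-1,1'-bi-2-naphtholate]3 (5 mol %), [2,4,6-(MeO)3C6H2]3P=O (5 mol %), 5 Å molecular sieves, THF, 23 °C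
Reagents that add atoms: trimethylsulfoxonium iodide, C[S+](C)(C)=O.[I-]
Why: The catalytic asymmetric Corey–Chaykovsky epoxidation of a methyl ketone should deliver the methylene group to one carbonyl face under control of the lanthanum–lithium binaphtholate complex, which tells the methyl group from the CH2CH2R chain and so sets the (2R) centre (future C2) independently of the remote ring stereocentres.

Step 6
Reactants: 7 (2R)-2-methyl-2-{2-[(1S,2S)-1,2,3-trimethylcyclohex-3-en-1-yl]ethyl}oxirane
Product: 8 [(2R)-2-hydroxy-2-methyl-4-[(1S,2S)-1,2,3-trimethylcyclohex-3-en-1-yl]butyl]triphenylphosphonium tetrafluoroborate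
Conditions: Ph3PH+ BF4−, MeCN, 40 °C
Reagents that add atoms: triphenylphosphonium tetrafluoroborate, c1ccc(cc1)[PH+](c1ccccc1)c1ccccc1.F[B-](F)(F)F
Why: Under mild proton activation with a non-nucleophilic counter-ion, triphenylphosphine should open the epoxide by SN2 attack at its CH2 terminus; the C2–O bond is not touched, so the configuration is retained.

Step 7
Reactants: 8 [(2R)-2-hydroxy-2-methyl-4-[(1S,2S)-1,2,3-trimethylcyclohex-3-en-1-yl]butyl]triphenylphosphonium tetrafluoroborate
Product: 9 [(2R)-2-methyl-2-[(trimethylsilyl)oxy]-4-[(1S,2S)-1,2,3-trimethylcyclohex-3-en-1-yl]butyl]triphenylphosphonium tetrafluoroborate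
Conditions: N-(trimethylsilyl)imidazole, CH2Cl2, 23 °C
Reagents that add atoms: N-(trimethylsilyl)imidazole, C[Si](C)(C)n1ccnc1
Why: Silylation of the tertiary alcohol masks O1, so that base later gives a neutral ylide and not a betaine that would collapse to an alkene and Ph3P=O.

Step 8
Reactants: 10 2,3,4-trimethoxyphenol
Product: 11 2-hydroxy-3,4,5-trimethoxybenzaldehyde
Conditions: MgCl2, Et3N, (CH2O)n, MeCN, reflux; aq. HCl work-up
Reagents that add atoms: formaldehyde (as paraformaldehyde), C=O
Why: Magnesium-phenoxide-directed ortho-formylation (chelate-controlled hydroxymethylation, then hydride transfer to a second formaldehyde) can only occur at the single free ortho position, which becomes C4a bearing C4.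

Step 9
Reactants: 11 2-hydroxy-3,4,5-trimethoxybenzaldehyde
Product: 12 3,3,4,5-tetramethoxy-6-oxocyclohexa-1,4-diene-1-carbaldehyde
Conditions: PhI(OAc)2, MeOH, 0 °C, short reaction time, used at once
Reagents that add atoms: methanol, CO
Why: Oxidative dearomatisation of a p-methoxyphenol with PhI(OAc)2 in methanol should trap the phenoxenium ion at the methoxy-bearing para carbon (C8) and give the p-quinone monoketal, in which C8a becomes the β-carbon of an enone.

Step 10
Reactants: 9 [(2R)-2-methyl-2-[(trimethylsilyl)oxy]-4-[(1S,2S)-1,2,3-trimethylcyclohex-3-en-1-yl]butyl]triphenylphosphonium tetrafluoroborate; 12 3,3,4,5-tetramethoxy-6-oxocyclohexa-1,4-diene-1-carbaldehyde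
Product: 16 (2R)-6,7,8-trimethoxy-2-methyl-2-{2-[(1S,2S)-1,2,3-trimethylcyclohex-3-en-1-yl]ethyl}-2H-chromen-5-ol, via ylide 13 (not isolated), via Z-alkenyl dienone silyl ether 14 (not isolated), via oxa-Michael adduct 15 (not isolated)
Conditions: KHMDS, THF, −78 °C; add 12, −78 → 0 °C; then Bu4NF, THF, 0 °C; then PPTS (1.5 equiv), MeOH, 23 °C
Reagents that add atoms: none
Why: Deprotonation of 9 gives the non-stabilised ylide 13, whose Wittig reaction with the formyl group of 12 (C4) should pass through a cis-oxaphosphetane to the Z-alkene 14 and so create C3=C4; fluoride then cleaves the silyl ether and the tertiary alkoxide O1 adds to C8a, the β-carbon of the C5 enone, to give 15, from which acid-induced ionisation of the C8 ketal, loss of the C8a proton and enolisation of the C5 ketone expel methanol and restore the benzene ring, creating O1–C8a. The closest known reaction types are the Z-selective Wittig olefination of aldehydes and the conjugate addition–aromatisation of nucleophiles on p-quinone monoketals. The pyran ring closes by a 6-endo-trig oxa-Michael addition. No stereocentre is created: C2 is carried in from 9 with its C–O bond untouched, and the transient sp3 centres C4a and C8a of 15 vanish on aromatisation. The step needs Z-selectivity and carbonyl (1,2) attack of the ylide in preference to conjugate attack: the first should follow from the non-stabilised ylide under lithium-free conditions at −78 °C (only the Z-isomer can reach C8a), the second from the much higher reactivity of the aldehyde, while the silyl ether keeps O1 from forming a betaine. The regiochemistry of aromatisation is fixed by the substrate, since methanol can only leave from the C8 ketal, which leaves 8-OMe in place and frees 5-OH.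

Compound list
1 | hex-5-enal | C=CCCCC=O | starting material
2 | 2-methylidenehex-5-enal | C=CCCC(=C)C=O | intermediate
3 | (3E)-3-methylpenta-1,3-diene | C/C=C(\C)C=C | starting material
4 | (1S,2R)-1-(but-3-en-1-yl)-2,3-dimethylcyclohex-3-ene-1-carbaldehyde | C=CCC[C@]1(C=O)CCC=C(C)[C@H]1C | intermediate
5 | 4-[(1R,2S)-1,2,3-trimethylcyclohex-3-en-1-yl]but-1-ene | C=CCC[C@]1(C)CCC=C(C)[C@H]1C | intermediate
6 | 4-[(1S,2S)-1,2,3-trimethylcyclohex-3-en-1-yl]butan-2-one | CC(=O)CC[C@]1(C)CCC=C(C)[C@H]1C | intermediate
7 | (2R)-2-methyl-2-{2-[(1S,2S)-1,2,3-trimethylcyclohex-3-en-1-yl]ethyl}oxirane | C[C@@]1(CC[C@]2(C)CCC=C(C)[C@H]2C)CO1 | intermediate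
8 | [(2R)-2-hydroxy-2-methyl-4-[(1S,2S)-1,2,3-trimethylcyclohex-3-en-1-yl]butyl]triphenylphosphonium tetrafluoroborate | O[C@](C)(CC[C@]1(C)CCC=C(C)[C@H]1C)C[P+](c1ccccc1)(c1ccccc1)c1ccccc1.F[B-](F)(F)F | intermediate
9 | [(2R)-2-methyl-2-[(trimethylsilyl)oxy]-4-[(1S,2S)-1,2,3-trimethylcyclohex-3-en-1-yl]butyl]triphenylphosphonium tetrafluoroborate | C[Si](C)(C)O[C@](C)(CC[C@]1(C)CCC=C(C)[C@H]1C)C[P+](c1ccccc1)(c1ccccc1)c1ccccc1.F[B-](F)(F)F | intermediate
10 | 2,3,4-trimethoxyphenol | COc1ccc(O)c(OC)c1OC | starting material
11 | 2-hydroxy-3,4,5-trimethoxybenzaldehyde | O=Cc1cc(OC)c(OC)c(OC)c1O | intermediate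
12 | 3,3,4,5-tetramethoxy-6-oxocyclohexa-1,4-diene-1-carbaldehyde | O=CC1=CC(OC)(OC)C(OC)=C(OC)C1=O | intermediate
13 | {(2R)-2-methyl-2-[(trimethylsilyl)oxy]-4-[(1S,2S)-1,2,3-trimethylcyclohex-3-en-1-yl]butylidene}triphenylphosphorane (ylide) | C[Si](C)(C)O[C@](C)(CC[C@]1(C)CCC=C(C)[C@H]1C)C=P(c1ccccc1)(c1ccccc1)c1ccccc1 | intermediate
14 | 4,4,5,6-tetramethoxy-2-[(1Z,3R)-3-methyl-3-[(trimethylsilyl)oxy]-5-[(1S,2S)-1,2,3-trimethylcyclohex-3-en-1-yl]pent-1-en-1-yl]cyclohexa-2,5-dien-1-one | C[Si](C)(C)O[C@](C)(CC[C@]1(C)CCC=C(C)[C@H]1C)/C=C\C1=CC(OC)(OC)C(OC)=C(OC)C1=O | intermediate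
15 | (2R)-6,7,8,8-tetramethoxy-2-methyl-2-{2-[(1S,2S)-1,2,3-trimethylcyclohex-3-en-1-yl]ethyl}-4a,8a-dihydro-2H-chromen-5(8H)-one (C4a and C8a transient, undefined) | COC1=C(OC)C(OC)(OC)C2O[C@](C)(CC[C@]3(C)CCC=C(C)[C@H]3C)C=CC2C1=O | intermediate
16 | (2R)-6,7,8-trimethoxy-2-methyl-2-{2-[(1S,2S)-1,2,3-trimethylcyclohex-3-en-1-yl]ethyl}-2H-chromen-5-ol | COc1c(O)c2c(c(OC)c1OC)O[C@](C)(CC[C@]1(C)CCC=C(C)[C@H]1C)C=C2 | target

Total step count: 10. Longest linear sequence: 8 steps (steps 1–7 and 10); steps 8 and 9 form the second branch.

Steps most likely to fail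

Step 10. The ylide may add in conjugate fashion to the electron-poor dienone instead of olefinating the aldehyde, it may lose silanolate by β-elimination, or Z-selectivity may erode; dienone aldehyde 12 may also decompose before it reacts. The fallback inverts olefination and dearomatisation and avoids 12 altogether. It sets out from 9 and 11: 11 is first converted into its potassium phenoxide (KHMDS, THF) and then treated with ylide 13 (from 9 and KHMDS, THF, −78 → 0 °C), which should give the aromatic Z-alkene 2,3,4-trimethoxy-6-[(1Z,3R)-3-methyl-3-[(trimethylsilyl)oxy]-5-[(1S,2S)-1,2,3-trimethylcyclohex-3-en-1-yl]pent-1-en-1-yl]phenol F1. Oxidation of F1 with PhI(OAc)2 in MeOH at 0 °C should then give dienone 14, where the fallback comes back to the route (Bu4NF, then PPTS, as in step 10).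

Step 2. Regiochemical leakage (the internal methyl group of the diene directs the opposite orientation), erosion of endo selectivity or insufficient facial control would each give isomers of 4 that are hard to remove. The fallback builds the ring by conjugate addition instead of cycloaddition; it uses no numbered compound and replaces 1–4. Commercial 3-methylcyclohex-2-en-1-one F2 is treated with but-3-enylmagnesium bromide under copper catalysis (Cu(OTf)2, chiral N-heterocyclic carbene ligand, Et2O, 0 °C) to set the quaternary centre, and the magnesium enolate is trapped with MeI (DMPU), which should give (2S,3S)-3-(but-3-en-1-yl)-2,3-dimethylcyclohexan-1-one F3 after separation of the C2 epimer. Kinetic enolisation on the CH2 side (LDA, THF, −78 °C) and trapping with PhNTf2 gives (5R,6S)-5-(but-3-en-1-yl)-5,6-dimethylcyclohex-1-en-1-yl trifluoromethanesulfonate F4, and iron-catalysed coupling with MeMgBr (Fe(acac)3, THF–NMP, 0 °C) comes back to the route at 5.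

Step 6. Under proton activation the epoxide may ionise at its tertiary carbon, which would lead to opening at the wrong terminus or to rearrangement to an aldehyde with loss of the C2 centre. The fallback opens the epoxide under basic conditions and builds the phosphonium salt afterwards. It sets out from 7: KPPh2 (THF, −78 → 0 °C) attacks the CH2 terminus and the alkoxide is trapped in the same flask with Me3SiCl, giving {(2R)-2-methyl-2-[(trimethylsilyl)oxy]-4-[(1S,2S)-1,2,3-trimethylcyclohex-3-en-1-yl]butyl}diphenylphosphane F5. Palladium-catalysed P-phenylation with iodobenzene (Pd2(dba)3, toluene, 110 °C) should give [(2R)-2-methyl-2-[(trimethylsilyl)oxy]-4-[(1S,2S)-1,2,3-trimethylcyclohex-3-en-1-yl]butyl]triphenylphosphonium iodide F6, which takes the place of 9 in step 10 and comes back to the route at ylide 13.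

Further compounds
F1 | step 10 | 2,3,4-trimethoxy-6-[(1Z,3R)-3-methyl-3-[(trimethylsilyl)oxy]-5-[(1S,2S)-1,2,3-trimethylcyclohex-3-en-1-yl]pent-1-en-1-yl]phenol | C[Si](C)(C)O[C@](C)(CC[C@]1(C)CCC=C(C)[C@H]1C)/C=C\c1cc(OC)c(OC)c(OC)c1O
F2 | step 2 | 3-methylcyclohex-2-en-1-one | CC1=CC(=O)CCC1
F3 | step 2 | (2S,3S)-3-(but-3-en-1-yl)-2,3-dimethylcyclohexan-1-one | C=CCC[C@]1(C)CCCC(=O)[C@H]1C
F4 | step 2 | (5R,6S)-5-(but-3-en-1-yl)-5,6-dimethylcyclohex-1-en-1-yl trifluoromethanesulfonate | C=CCC[C@]1(C)CCC=C(OS(=O)(=O)C(F)(F)F)[C@H]1C
F5 | step 6 | {(2R)-2-methyl-2-[(trimethylsilyl)oxy]-4-[(1S,2S)-1,2,3-trimethylcyclohex-3-en-1-yl]butyl}diphenylphosphane | C[Si](C)(C)O[C@](C)(CC[C@]1(C)CCC=C(C)[C@H]1C)CP(c1ccccc1)c1ccccc1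
F6 | step 6 | [(2R)-2-methyl-2-[(trimethylsilyl)oxy]-4-[(1S,2S)-1,2,3-trimethylcyclohex-3-en-1-yl]butyl]triphenylphosphonium iodide | C[Si](C)(C)O[C@](C)(CC[C@]1(C)CCC=C(C)[C@H]1C)C[P+](c1ccccc1)(c1ccccc1)c1ccccc1.[I-]
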